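No flask can show more target than capture has made of it, so the share asked for is a capture race followed by a decay, and I solved each end apart.

| flask | starting material | first nucleophile | second nucleophile | temperature | remark | time |
|---|---|---|---|---|---|---|
| cedar | 0.50 M | 0.50 M | 0.60 M | 20 °C | run made earlier |  |
| ash | 0.50 M | 0.50 M | 0.40 M | 31 °C | run made earlier |  |
| larch | 0.50 M | 0.50 M | 0.90 M | 20 °C | run made earlier |  |
| Saturday's | 0.50 M (fed, over 3.0 h) | 0.500 M | 0.600 M | 25 °C | all else is in the flask from the start; the feed brings no volume worth counting | 40 h |
| Thursday's | 0.50 M | 0.500 M (fed, over 30 h) | 0.600 M |  | the addition at 5 °C, then warmed to 25 °C; the feed brings no volume worth counting | 40 h |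
| Sunday's | 0.50 M | 0.500 M | 0.600 M | 25 °C | everything together at the start | 40 h |
| Wednesday's | 0.50 M | 0.500 M (fed, over 30 h) | 0.600 M | 25 °C | all else is in the flask from the start; the feed brings no volume worth counting | 40 h |
| Monday's | 0.50 M | 0.500 M | 0.600 M |  | everything together at the start at 5 °C, warmed to 25 °C at 30 h | 40 h |

| run | time / h | target / % | other capture product / % |
|---|---|---|---|
| cedar | 3.00 | 18.6 | 5.2 |
| cedar | 6.00 | 33.0 | 9.3 |
| cedar | 10.0 | 42.9 | 14.9 |
| cedar | 15.0 | 49.3 | 17.6 |
| cedar | 20.0 | 52.8 | 20.5 |
| cedar | 25.0 | 53.4 | 23.1 |
| ash | 2.50 | 32.8 | 8.4 |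
| ash | 4.00 | 40.6 | 11.2 |
| ash | 6.00 | 45.4 | 15.4 |
| ash | 10.0 | 43.3 | 18.5 |
| ash | 15.0 | 38.0 | 21.2 |
| ash | 20.0 | 29.4 | 22.0 |
| ash | 30.0 | 16.7 | 23.8 |
| larch | 5.00 | 26.2 | 11.8 |
| larch | 10.0 | 39.3 | 18.6 |
| larch | 15.0 | 45.0 | 24.0 |
| larch | 20.0 | 47.5 | 26.8 |
| larch | 25.0 | 47.2 | 29.6 |
| larch | 30.0 | 46.9 | 32.3 |

(scatter of a reading: 0.5 percentage points)

- the analysis behind the earlier runs scatters by 0.5 percentage points, standard deviation
- candidate steps: first nucleophile + intermediate -> target; target -> over-reaction product A; second nucleophile + intermediate -> other capture product; starting material <-> intermediate; target -> over-reaction product B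

- the flask that comes out highest in share of target in target plus other capture product, or "all alike" when all lie within 1.5 percentage points (Saturday's / Thursday's / Sunday's / Wednesday's / Monday's / all alike)
- share of target in target plus other capture product at the end, Saturday's
- share of target in target plus other capture product at the end, Thursday's
- share of target in target plus other capture product at the end, Sunday's
- share of target in target plus other capture product at the end, Wednesday's
- share of target in target plus other capture product at the end, Monday's

I began with Sunday's flask, everything together at 25 °C. The first readings gave a pseudo-first-order capture constant, 0.0906 /h in the cedar run and 0.212 /h in the ash run. Taking 25 °C as near the middle, I used their geometric mean, which puts the mean time of capture τ at 7.21 h.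

By its last reading the cedar run should have captured 89.6 %, but target and other capture product held 76.5 %. Spreading that gap over a typical target of 42.9 % gave a loss constant of 0.0122 /h. The ash run's tail read 0.0566 /h. I carried k_L, the first-order loss constant of target at 25 °C, their geometric mean 0.0263 /h, with survival f = exp(−k_L(t − τ)).

Now the two ends. The cedar run, scaled to full capture, leaves 25.8 % as other capture product. I took that split from 20 °C over to 25 °C unchanged, as an assumption, so both ends are estimates. With it, my end for a Sunday's flask losing no target was 74.2 %. My end for one losing target at the ash rate was 31.1 %. I put Sunday's flask between them, since k_L is slower than the ash rate. With f = 42.2 % I committed to 54.9 %.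

The forecast chose Monday's, with Saturday's 58 %, Thursday's 62 %, Sunday's 57.5 %, Wednesday's 34 % and Monday's 71 %: “Feeding the first nucleophile starves capture. Monday's cold hold protects target and improves selectivity, so it wins.” My Sunday's figure stood lower than the forecast's.

The flasks gave Monday's as highest, with Saturday's 52.7 %, Thursday's 63.1 %, Sunday's 51.7 %, Wednesday's 29.2 % and Monday's 70.7 %.

    first nucleophile + intermediate → target (k = 150 /M/h, Ea = 42.0 kJ/mol)
    target → over-reaction product A (k = 0.0250 /h, Ea = 103 kJ/mol)
    second nucleophile + intermediate → other capture product (k = 33.0 /M/h, Ea = 54.0 kJ/mol)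
    starting material ⇌ intermediate (K = 0.00630, k = 0.210 /h, Ea = 85.0 kJ/mol, ΔH = −35.0 kJ/mol)
    target → over-reaction product B (k = 7.00 × 10⁻⁴ /h, Ea = 114 kJ/mol)
    (constants at 25 °C)

In Sunday's flask the forward step of starting material had a half-life of 3.3 h, shorter than the 28 h of target passing into over-reaction product A, and f applied to the 70.8 % in target and its two products gives 29.9 %, where target stood at 30.5 %. Monday's flask had 10.0 h warm, so k_L gives a survival of 76.9 %, which on its 62.6 % makes 48.1 %, against a target of 50.3 %.

All runs stem from a simulated flask on assumed constants; scatter was added.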